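**Retrosynthetic overview**
1. Disconnect the stilbene C=C by Horner–Wadsworth–Emmons olefination. This gives a benzodioxane aldehyde and a bis-silyl-protected 3,5-dihydroxybenzylphosphonate.
2. Disconnect the benzodioxane through both C–O bonds: a cis-epoxide opened at the benzylic carbon by 4-fluoro-3-hydroxybenzaldehyde (inversion), then intramolecular SNAr by the C-3 alkoxide (retention). Net result: cis-epoxide gives the trans-(2R,3R) dioxane, and the fluorine para to CHO fixes the regiochemistry.
3. The cis-epoxide comes from Jacobsen epoxidation of a Z-cinnamyl silyl ether, made by Sonogashira coupling and Lindlar reduction of commercial 4-bromo-2,6-dimethoxyphenol.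
4. Ring order: the epoxide ring forms in step 4, the 1,4-dioxane ring in step 8; all arenes are purchased.

Assumption: all starting materials below are commercially available (TBS-propargyl ether and the silyl chlorides included).

**Step 1**
Reactants: 1 (4-bromo-2,6-dimethoxyphenol), 2 (TIPSCl)
Product: 3 (triisopropyl(4-bromo-2,6-dimethoxyphenoxy)silane)
Conditions: TIPSCl, imidazole, DMF, 50 °C
Reagents that add atoms: TIPSCl, CC(C)[Si](Cl)(C(C)C)C(C)C
Why: Silylation of the phenol gives a base-stable aryl TIPS ether that survives the later carbonate/DMF cascade; no stereocenters are involved.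

**Step 2**
Reactants: 3, 4 (tert-butyldimethyl(prop-2-yn-1-yloxy)silane)
Product: 5 (aryl alkyne, ArC≡C–CH2OTBS)
Conditions: Pd(PPh3)2Cl2 (5 mol%), CuI (10 mol%), iPr2NH, DMF, 80 °C
Reagents that add atoms: none (alkyne 4 is a listed reactant)
Why: Sonogashira coupling builds the C3 side chain in one step.

**Step 3**
Reactants: 5
Product: 6 ((Z)-ArCH=CH–CH2OTBS)
Conditions: H2 (1 atm), Lindlar catalyst, quinoline, EtOAc, rt
Reagents that add atoms: none (H2 only)
Why: Lindlar semihydrogenation adds H2 syn across the alkyne, so the alkene is Z, which is required for the trans-dioxane later.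

**Step 4**
Reactants: 6, 7 (NaOCl)
Product: 8 (cis-(2R,3S)-epoxide, ArCH(O)CH–CH2OTBS)
Conditions: (S,S)-Jacobsen Mn(salen)Cl (5 mol%), 4-phenylpyridine N-oxide, NaOCl (pH 11), CH2Cl2, 0 °C
Reagents that add atoms: sodium hypochlorite, [Na+].[O-]Cl (supplies the epoxide O)
Why: Jacobsen–Katsuki epoxidation of a cis-aryl alkene gives the cis-epoxide with high ee. The (S,S) catalyst is expected to give (2R,3S) by analogy with cis-β-methylstyrene and cis-cinnamate epoxidation. This sets the only two stereocenters.

**Step 5**
Reactants: 9 (methyl 3,5-dihydroxybenzoate), 10 (TBSCl)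
Product: 11 (methyl 3,5-bis(TBSO)benzoate)
Conditions: TBSCl, imidazole, DMF, rt
Reagents that add atoms: TBSCl, CC(C)(C)[Si](C)(C)Cl
Why: Bis-silylation protects the resorcinol OH groups for the HWE step.

**Step 6**
Reactants: 11
Product: 12 ((3,5-bis(TBSO)phenyl)methanol)
Conditions: DIBAL-H, CH2Cl2, −78 °C → 0 °C
Reagents that add atoms: none (hydride only)
Why: DIBAL reduces the ester to the benzylic alcohol; the aryl silyl ethers are untouched.

**Step 7**
Reactants: 12, 13 (triethyl phosphite)
Product: 14 (diethyl 3,5-bis(TBSO)benzylphosphonate)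
Conditions: P(OEt)3, ZnI2, THF, reflux
Reagents that add atoms: triethyl phosphite, CCOP(OCC)OCC
Why: ZnI2-mediated Arbuzov-type conversion of a benzylic alcohol to the phosphonate.

**Step 8 (key step)**
Reactants: 8, 15 (4-fluoro-3-hydroxybenzaldehyde)
Product: 16 (trans-(2R,3R)-benzodioxane aldehyde, CH2OTBS, aryl OTIPS)
Conditions: Cs2CO3 (2 equiv), DMF, 90–100 °C (epoxide 1.2 equiv)
Reagents that add atoms: none (Cs2CO3 is base only; HF is lost as CsF)
Why: The phenoxide opens the cis-epoxide at the benzylic carbon by SN2 with inversion. The resulting C-3 alkoxide then closes the dioxane by intramolecular SNAr on the C–F carbon para to CHO, with retention at that carbon. Benzylic inversion plus C-3 retention converts the cis-epoxide (2R,3S) into the trans-(R,R) dioxane. The fluorine position places CHO para to the O on the CH(CH2OTBS) carbon, as in the target.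

**Step 9**
Reactants: 16, 14
Product: 17 (fully silyl-protected target, (E)-stilbene)
Conditions: NaH, THF, 0 °C → rt, dark
Reagents that add atoms: none (the phosphonate is a listed reactant)
Why: Horner–Wadsworth–Emmons olefination gives the E-stilbene selectively; the stereocenters are not affected.

**Step 10**
Reactants: 17
Product: 18 (target)
Conditions: TBAF (8 equiv), AcOH (8 equiv), THF, 0 °C → rt, dark
Reagents that add atoms: none (fluoride removes silyl groups; H comes from AcOH/water)
Why: Buffered fluoride cleaves the primary TBS, aryl TIPS and two aryl TBS ethers in one step. AcOH limits phenoxide-driven benzylic ionization, so the trans configuration is kept.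

**Compound list**

| # | Name | SMILES | Role |
|---|---|---|---|
| 1 | 4-bromo-2,6-dimethoxyphenol | COc1cc(Br)cc(OC)c1O | starting material |
| 2 | triisopropylsilyl chloride | CC(C)[Si](Cl)(C(C)C)C(C)C | starting material (reagent) |
| 3 | aryl TIPS ether of 1 | COc1cc(Br)cc(OC)c1O[Si](C(C)C)(C(C)C)C(C)C | intermediate |
| 4 | TBS propargyl ether | C#CCO[Si](C)(C)C(C)(C)C | starting material |
| 5 | aryl alkyne | COc1cc(C#CCO[Si](C)(C)C(C)(C)C)cc(OC)c1O[Si](C(C)C)(C(C)C)C(C)C | intermediate |
| 6 | (Z)-alkene | COc1cc(/C=C\CO[Si](C)(C)C(C)(C)C)cc(OC)c1O[Si](C(C)C)(C(C)C)C(C)C | intermediate |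
| 7 | sodium hypochlorite | [Na+].[O-]Cl | starting material (oxidant) |
| 8 | cis-(2R,3S)-epoxide | COc1cc([C@@H]2O[C@@H]2CO[Si](C)(C)C(C)(C)C)cc(OC)c1O[Si](C(C)C)(C(C)C)C(C)C | intermediate |
| 9 | methyl 3,5-dihydroxybenzoate | COC(=O)c1cc(O)cc(O)c1 | starting material |
| 10 | TBSCl | CC(C)(C)[Si](C)(C)Cl | starting material (reagent) |
| 11 | methyl 3,5-bis(TBSO)benzoate | COC(=O)c1cc(O[Si](C)(C)C(C)(C)C)cc(O[Si](C)(C)C(C)(C)C)c1 | intermediate |
| 12 | (3,5-bis(TBSO)phenyl)methanol | OCc1cc(O[Si](C)(C)C(C)(C)C)cc(O[Si](C)(C)C(C)(C)C)c1 | intermediate |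
| 13 | triethyl phosphite | CCOP(OCC)OCC | starting material (reagent) |
| 14 | diethyl 3,5-bis(TBSO)benzylphosphonate | CCOP(=O)(OCC)Cc1cc(O[Si](C)(C)C(C)(C)C)cc(O[Si](C)(C)C(C)(C)C)c1 | intermediate |
| 15 | 4-fluoro-3-hydroxybenzaldehyde | O=Cc1ccc(F)c(O)c1 | starting material |
| 16 | trans-(2R,3R)-benzodioxane aldehyde | COc1cc([C@H]2Oc3cc(C=O)ccc3O[C@@H]2CO[Si](C)(C)C(C)(C)C)cc(OC)c1O[Si](C(C)C)(C(C)C)C(C)C | intermediate |
| 17 | protected target | COc1cc([C@H]2Oc3cc(/C=C/c4cc(O[Si](C)(C)C(C)(C)C)cc(O[Si](C)(C)C(C)(C)C)c4)ccc3O[C@@H]2CO[Si](C)(C)C(C)(C)C)cc(OC)c1O[Si](C(C)C)(C(C)C)C(C)C | intermediate |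
| 18 | target | COc1cc([C@H]2Oc3cc(/C=C/c4cc(O)cc(O)c4)ccc3O[C@@H]2CO)cc(OC)c1O | target |

**Step count:** 10 steps in total; longest linear sequence is 7 (steps 1, 2, 3, 4, 8, 9, 10).

**Three steps most likely to fail**
1. **Step 4 (Jacobsen epoxidation of the Z-alkene).** The ee may be modest, or the electron-rich epoxide may open or isomerize on silica. Fallback: Sharpless asymmetric dihydroxylation of the E-alkene, then cyclic sulfate. Open the sulfate at the benzylic carbon with 4-benzyloxy-3-hydroxybenzaldehyde, remove the benzyl group, and close the ring by intramolecular SN2 at C-2 (double inversion gives trans).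
2. **Step 8 (epoxide opening/SNAr cascade).** The phenoxide may attack C-2 instead of the benzylic carbon, react through an SN1-like path that scrambles the benzylic center, or self-condense by intermolecular SNAr. Fallback: make the open benzylic aryl ether from 3-hydroxy-4-iodobenzaldehyde and close the ring by Cu-catalysed intramolecular O-arylation (CuI/N,N-dimethylglycine), replacing SNAr.
3. **Step 10 (global desilylation).** Fluoride can cause phenoxide-driven benzylic ionization or stilbene isomerization. Fallback: switch the protecting-group set to MOM ethers (bis-MOM phosphonate, MOM on the syringyl phenol and primary OH) so the last step is acid (HCl/MeOH) instead of fluoride.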